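## Structural features

The target is an unsymmetrical biflavone with no stereocentre. It consists of two 2-aryl-4H-chromen-4-one units, each with a benzo ring A, a pyranone ring C and a 2-aryl ring B. Unit 1 (unprimed numbers) is 5-hydroxy-7-methoxy-2-(4-methoxyphenyl)chromone and unit 2 (double-primed chromone numbers) is a 5,7-dihydroxy-2-arylchromone; one diaryl ether oxygen joins C8 of unit 1 to the para carbon C4' of ring B of unit 2. Ring A of unit 1 is 1,2,3,5-tetraoxygenated and its four oxygens all differ: ring oxygen O1 on C8a, aryloxy on C8, methoxy on C7, hydroxyl on C5. The real difficulty is therefore regiochemical: placing the aryloxy group at C8 and not C6, telling the four oxygens apart, and building the second chromone without harming the first. Fragile features are the three free phenols, the two methyl ethers that must outlast every other O-protecting group, the reducible C2=C3 enone of each chromone, and the 5-hydroxy-8-oxygenated chromone, which can open and reclose to the 6-oxygenated isomer in hot strong acid (Wessely–Moser rearrangement). The key step exploits the fact that carbonyl carbon C4 is bonded to C4a, which is ortho to C8a carrying O1, which in turn neighbours the aryloxy carbon C8. A salicylaldehyde whose formyl carbon is the future C4 and whose only free phenol is the future O1 can therefore be annulated only to the 8-aryloxy chromone.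

## Logic of the disconnections

**20 to 19.** The three O–CH2Ph bonds (O5 of unit 1, O5'' and O7'' of unit 2) are cut. Benzyl is orthogonal to the two methyl ethers and leaves under neutral conditions, so no hot acid meets the free 5-hydroxy-8-aryloxy chromone. The forward step must cleave three benzyl ethers without reducing either C2=C3 bond.

**19 to 18.** The O1''–C2'' bond of ring C of unit 2 is cut, giving the open 1,3-dione. Only one phenol of 18 is free, so the closure has no regiochemical choice. The forward step needs acid mild enough for the benzyl ethers.

**18 to 15 and 17.** The C2''–C3'' bond is cut (crossed Claisen condensation). This is the convergent cut: it splits the molecule into the complete unit-1 chromone carrying an unhindered benzoate and a simple acetophenone. The enolate of 17 must acylate at the ester of 15 faster than it adds to the chromone of 15.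

**17 to 16.** Two O–benzyl bonds are cut. The hydrogen-bonded ortho hydroxyl is the least reactive, so it should stay free without help.

**15 to 9 and 13 (key).** The C3–C4 and O1–C2 bonds of ring C of unit 1 are cut. Ring C and the attachment of ring B come from one annulation, and the 8-versus-6 question is reduced to where the single free phenol of 9 sits. The forward step needs phenol-directed activation of the formyl C–H bond, tolerance of ester and benzyl ether, and dehydration of 14.

**13 to 10 and 11.** The bond between the carbonyl carbon and the ylide carbon is cut (acylation of 12). Both partners are commercial.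

**9 to 8.** The C4a–CHO bond is cut. In 8 one ortho position of the phenol carries the aryloxy group, so ortho-formylation has one site only. The forward step must work at a carbon flanked by hydroxyl and benzyloxy.

**8 to 6.** The C8a–O bond is traced back to C–Br (through 7). A free hydroxyl at this carbon during ether formation would be a second arylation site and would allow Smiles-type aryl migration between neighbouring oxygens. It would also later force a selective mono-benzylation of a resorcinol. A bromine placeholder removes all three problems at the cost of one step, and the forward step must turn C–Br into C–OH beside a methyl ester.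

**6 to 5.** One O–benzyl bond is cut. In 5 there is only one hydroxyl, so the benzylation is unambiguous.

**5 to 3.** The C5–O bond is traced back to C–H (through 4). This C–H is the only one in 3 with no ortho substituent, so sterically controlled borylation can select it. It also means the phenol used for ether formation need not carry a para formyl group, which would make it a poor nucleophile.

**3 to 1 and 2.** The diaryl ether C–O bond on the benzoate side is cut (nucleophilic aromatic substitution). Both partners are commercial. The forward step needs a 2,6-disubstituted phenoxide to displace fluoride para to an ester.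

## Other disconnections considered

**Alternative 1:** The cut runs through ring B of unit 2 (C3'–C4' and C5'–C6'), so the para-aryloxybenzoate is assembled and not bought. The aryl ethynyl ether A1 would add across C3 and C6 of methyl coumalate A2 in an inverse-demand Diels–Alder reaction, and the bicyclic lactone would lose CO2 to give benzoate A3.
- In favour: the polarisation of the partners places the ester para to the aryloxy group. The ether oxygen is already in place, so no flanked phenoxide has to displace fluoride at high temperature. A3 carries the two future ring-A oxygens of unit 1 in clearly different form (a methoxymethyl ether and a dioxolane-masked aldehyde).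
- Against: ring B of unit 2 is the one ring of the target that can be bought complete. A1 needs a multistep preparation through a dichlorovinyl ether and strong base, and aryl ynol ethers are delicate. After A3, acetal hydrolysis, Baeyer–Villiger oxidation, benzylation, removal of the methoxymethyl group and formylation would still be needed to reach 9.
- Comparison: on structure it ends at the same diaryl ether skeleton as 3 and 6 and leaves the chromone regiochemistry to be solved as in the chosen plan. On mechanism it replaces a polar substitution by a pericyclic reaction of well-defined regiochemistry; in avoiding substitution at a flanked phenoxide it is the better of the two. In differentiating the ring-A oxygens it is the equal of the chosen plan. On step economy it is clearly worse, roughly twice the steps to 9.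

**Alternative 2:** The cut is the C4a''–C5'' bond of ring A of unit 2, folded from a polyketide-type chain. Mg(OMe)2 in methanol would open the hydroxypyranone A4, and the magnesium-chelated chain would close by intramolecular Claisen condensation to the trihydroxychalcone A5. An oxidative cyclisation (I2 in DMSO) would then be needed to reach the flavone.
- In favour: unit 2 needs no protecting groups, which is better than the chosen plan (no step 8, a lighter step 11). The symmetric trihydroxyphenyl ketone cannot close to a wrong flavone isomer.
- Against: A4 must be made by acylating a pyranone dianion with a cinnamoyl donor that is also a Michael acceptor. The chain can fold in the aldol sense to a resorcylate instead of the Claisen sense. Methoxide meets the free 5-hydroxychromone of unit 1. The final oxidation must be run on a free phloroglucinol ring that iodinates easily.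
- Comparison: on structure it changes only the endgame; unit 1 would still come from something like steps 1 to 7, with the benzoate replaced by a cinnamoyl handle. On mechanism a chelation-controlled intramolecular Claisen condensation replaces the intermolecular one of step 9; it is equal in principle but adds a mode-selectivity question and an oxidation. On step economy it is about equal to steps 8 to 11 and better in protecting-group count.

**Alternative 3:** The cut is the C4–C4a bond of unit 1. The (Z)-β-aryloxycinnamic acid A6 would be activated by Eaton's reagent, and the acylium carbon would attack the ring carbon between the enol-ether-bearing and hydroxyl-bearing carbons (Friedel–Crafts closure of the Ruhemann type), giving chromone A7.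
- In favour: no transition metal and no formylation are needed. The chromone is reached from a phenol in about three operations (addition to a propiolic ester, saponification, cyclisation), equal to or one step shorter than steps 5 to 7. The attacked carbon is the only free position ortho to the enol ether oxygen, so the closure is as unambiguous as in the chosen plan. The 5-hydroxyl appears unprotected, which is better.
- Against: the regiochemical question only moves upstream. A6 requires the hindered hydroxyl next to the aryloxy group of a resorcinol, not the freer one, to add to the propiolate; otherwise the 6-aryloxy series results, so the other hydroxyl needs protection anyway. The free 5-hydroxy-8-aryloxychromone would form in hot strong acid, where Wessely–Moser isomerisation becomes conceivable. The acetyl handle of A7 would force unit 2 to be built by acylating its enolate with a hindered 2,6-dioxygenated benzoate.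
- Comparison: on structure both plans reach the same 8-aryloxy chromone through a blocked ortho position. On mechanism it is electrophilic substitution in strong acid against chelation-directed acyl C–H functionalisation under nearly neutral conditions; the latter is kinder to the benzyl ether and the substitution pattern. On step economy it is about equal up to the chromone and better in metal cost, but worse in the endgame.

Key step: step 7

## Route

Remark: 16 is used as its dried commercial monohydrate.

**Step 1**
Reactants: 1 2-bromo-6-methoxyphenol; 2 methyl 4-fluorobenzoate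
Product: 3 methyl 4-(2-bromo-6-methoxyphenoxy)benzoate
Conditions: Cs2CO3 (1.5 equiv), 2 (1.2 equiv), dry DMSO, 120 °C
Reagents that add atoms: none
Why: Nucleophilic aromatic substitution: the caesium phenoxide of 1, which has no electron-withdrawing group, adds para to the ester of 2 and fluoride leaves; 1 has no second hydroxyl, so neither double arylation nor aryl migration is possible.

**Step 2**
Reactants: 3 methyl 4-(2-bromo-6-methoxyphenoxy)benzoate
Product: 5 methyl 4-(2-bromo-4-hydroxy-6-methoxyphenoxy)benzoate, via aryl pinacol boronate 4 (not isolated)
Conditions: [Ir(OMe)(cod)]2 (cod = 1,5-cyclooctadiene, 1.5 mol %), 4,4'-di-tert-butyl-2,2'-bipyridine (3 mol %), B2pin2 (0.7 equiv), THF, 65 °C; then 30% aq H2O2, NaHCO3, THF/H2O, 0 °C to rt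
Reagents that add atoms: bis(pinacolato)diboron, CC1(C)OB(OC1(C)C)B1OC(C)(C)C(C)(C)O1 (boryl group of 4); hydrogen peroxide, OO (oxygen of 5)
Why: Iridium-catalysed aromatic C–H borylation (Hartwig–Miyaura type) is sterically controlled, and the only C–H bond of 3 without an ortho substituent is the one para to the ether oxygen in the brominated ring; aryl bromide and ester are tolerated, and oxidation of the C–B bond gives the phenol.

**Step 3**
Reactants: 5 methyl 4-(2-bromo-4-hydroxy-6-methoxyphenoxy)benzoate
Product: 6 methyl 4-[4-(benzyloxy)-2-bromo-6-methoxyphenoxy]benzoate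
Conditions: BnBr (1.2 equiv), K2CO3 (1.5 equiv), DMF, rt
Reagents that add atoms: benzyl bromide, BrCc1ccccc1
Why: Williamson etherification of the only phenol present, so no selectivity is required.

**Step 4**
Reactants: 6 methyl 4-[4-(benzyloxy)-2-bromo-6-methoxyphenoxy]benzoate
Product: 8 methyl 4-[4-(benzyloxy)-2-hydroxy-6-methoxyphenoxy]benzoate, via aryl pinacol boronate 7 (not isolated)
Conditions: B2pin2 (1.3 equiv), Pd(dppf)Cl2 (dppf = 1,1'-bis(diphenylphosphino)ferrocene, 5 mol %), KOAc (3 equiv), 1,4-dioxane, 90 °C; then 30% aq H2O2, NaHCO3, THF/H2O, 0 °C to rt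
Reagents that add atoms: bis(pinacolato)diboron, CC1(C)OB(OC1(C)C)B1OC(C)(C)C(C)(C)O1 (boryl group of 7); hydrogen peroxide, OO (oxygen of 8)
Why: Miyaura borylation (oxidative addition of the aryl bromide to zerovalent palladium, acetate-assisted transmetalation, reductive elimination) followed by oxidation of the boronate; the weakly basic conditions should leave the methyl ester and benzyl ether untouched.

**Step 5**
Reactants: 8 methyl 4-[4-(benzyloxy)-2-hydroxy-6-methoxyphenoxy]benzoate
Product: 9 methyl 4-[4-(benzyloxy)-3-formyl-2-hydroxy-6-methoxyphenoxy]benzoate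
Conditions: MgCl2 (3 equiv), Et3N (6 equiv), (CH2O)n (8 equiv), MeCN, 80 °C; 1 M HCl work-up
Reagents that add atoms: formaldehyde (from paraformaldehyde), C=O
Why: Magnesium-mediated ortho-formylation of a phenol (Casnati–Skattebøl reaction): the magnesium phenoxide delivers formaldehyde to the ortho carbon and a second formaldehyde oxidises the benzylic alkoxide by hydride transfer; one ortho position carries the aryloxy group, so only the carbon between hydroxyl and benzyloxy can react, as with 3,5-dialkoxyphenols.

**Step 6**
Reactants: 10 4-methoxybenzoyl chloride; 11 trimethylsulfoxonium iodide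
Product: 13 dimethylsulfoxonium 2-(4-methoxyphenyl)-2-oxoethylide, via dimethylsulfoxonium methylide 12 (not isolated)
Conditions: 11 (3.0 equiv), KOt-Bu (3.0 equiv), THF, reflux; then 10 (1.0 equiv), 0 °C to rt
Reagents that add atoms: none
Why: Deprotonation of 11 gives methylide 12, which is C-acylated by the acid chloride; a second equivalent of 12 removes the acidic proton between carbonyl and sulfur to give the stabilised ylide.

**Step 7**
Reactants: 9 methyl 4-[4-(benzyloxy)-3-formyl-2-hydroxy-6-methoxyphenoxy]benzoate; 13 dimethylsulfoxonium 2-(4-methoxyphenyl)-2-oxoethylide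
Product: 15 methyl 4-[[5-(benzyloxy)-7-methoxy-2-(4-methoxyphenyl)-4-oxo-4H-chromen-8-yl]oxy]benzoate, via 1,3-diketone 14 (not isolated)
Conditions: [(C5Me5)RhCl2]2 (4 mol %), AgSbF6 (16 mol %), NaOAc (30 mol %), PivOH (1.0 equiv), 13 (1.5 equiv), ClCH2CH2Cl, 100 °C, N2
Reagents that add atoms: none
Why: Chloride abstraction by AgSbF6 gives a cationic (C5Me5)Rh species of trivalent rhodium that binds the phenoxide of 9 and cleaves the adjacent formyl C–H bond by acetate-assisted metalation to a five-membered acyl rhodacycle. Ylide 13 coordinates through carbon and loses dimethyl sulfoxide to give a rhodium carbene into which the acyl group migrates; protonation of the resulting rhodium alkyl by pivalic acid releases 1,3-diketone 14 and returns the catalyst, so C3–C4 is formed without an external oxidant. The closest known reaction type is the annulation of salicylaldehydes with aroyl sulfoxonium ylides under trivalent rhodium catalysis to give 2-arylchromones. Ring C closes by condensation: the phenol oxygen adds to the anisyl ketone of 14 (6-exo-trig) and the hemiketal loses water in the acidic medium, forming O1–C2. No stereocentre is created. The step needs regioselectivity for the 8-aryloxy chromone and chemoselectivity for the formyl C–H bond: the first is secured because the only free phenol of 9 is the one next to the aryloxy carbon (the other ortho oxygen is benzylated and can neither direct the metal nor cyclise), the second because the phenoxide holds rhodium beside the formyl group while the ester, the ethers and the aryl C–H bonds offer no comparable chelate. If some 14 persists, brief warming with TsOH should complete the dehydration.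

**Step 8**
Reactants: 16 1-(2,4,6-trihydroxyphenyl)ethanone
Product: 17 1-[2,4-bis(benzyloxy)-6-hydroxyphenyl]ethanone
Conditions: BnBr (2.1 equiv), K2CO3 (2.2 equiv), DMF, rt to 50 °C
Reagents that add atoms: benzyl bromide, BrCc1ccccc1
Why: Williamson etherification in which the para hydroxyl and one ortho hydroxyl are alkylated, while the last ortho hydroxyl is held in a strong hydrogen bond to the carbonyl and should stay free.

**Step 9**
Reactants: 15 methyl 4-[[5-(benzyloxy)-7-methoxy-2-(4-methoxyphenyl)-4-oxo-4H-chromen-8-yl]oxy]benzoate; 17 1-[2,4-bis(benzyloxy)-6-hydroxyphenyl]ethanone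
Product: 18 1-[2,4-bis(benzyloxy)-6-hydroxyphenyl]-3-[4-[[5-(benzyloxy)-7-methoxy-2-(4-methoxyphenyl)-4-oxo-4H-chromen-8-yl]oxy]phenyl]propane-1,3-dione
Conditions: 17 (1.3 equiv), LiN(SiMe3)2 (4.0 equiv), THF, −78 to −10 °C; then 15 (1.0 equiv), −78 °C to rt; 1 M HCl
Reagents that add atoms: none
Why: Crossed Claisen condensation: the doubly deprotonated ketone (phenoxide and enolate) attacks the unhindered para-aryloxybenzoate and methoxide leaves, the product being protected as its enolate; the chromone of 15 has no acidic proton and its C2 is a β,β-disubstituted, oxygen-deactivated acceptor, so ester acylation should be faster than conjugate addition.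

**Step 10**
Reactants: 18 (the 1,3-dione of step 9)
Product: 19 5-(benzyloxy)-8-[4-[5,7-bis(benzyloxy)-4-oxo-4H-chromen-2-yl]phenoxy]-7-methoxy-2-(4-methoxyphenyl)-4H-chromen-4-one
Conditions: H2SO4 (cat.), AcOH, 80 °C
Reagents that add atoms: none
Why: Acid-catalysed cyclodehydration of a 1-(2-hydroxyaryl)-1,3-dione: the only free phenol adds to the carbonyl next to ring B and water is lost to close the pyranone; any benzyl ether loosened by the acid would be removed in step 11 anyway.

**Step 11**
Reactants: 19 (the tribenzyl biflavone of step 10)
Product: 20 8-[4-(5,7-dihydroxy-4-oxo-4H-chromen-2-yl)phenoxy]-5-hydroxy-7-methoxy-2-(4-methoxyphenyl)-4H-chromen-4-one (CNP0259871.0)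
Conditions: H2 (1 atm), 10% Pd on carbon, THF/MeOH 2:1, rt
Reagents that add atoms: none
Why: Hydrogenolysis of three aryl benzyl ethers; methyl ethers and the diaryl ether are inert, and the chromone C2=C3 bond (a vinylogous ester) should be reduced far more slowly than benzyl C–O bonds are cleaved, so the reaction is stopped after three equivalents of hydrogen.

## Compound list

1 | 2-bromo-6-methoxyphenol | COc1cccc(Br)c1O | starting material
2 | methyl 4-fluorobenzoate | COC(=O)c1ccc(F)cc1 | starting material
3 | methyl 4-(2-bromo-6-methoxyphenoxy)benzoate | COC(=O)c1ccc(Oc2c(OC)cccc2Br)cc1 | intermediate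
4 | methyl 4-[2-bromo-6-methoxy-4-(4,4,5,5-tetramethyl-1,3,2-dioxaborolan-2-yl)phenoxy]benzoate | COC(=O)c1ccc(Oc2c(OC)cc(B3OC(C)(C)C(C)(C)O3)cc2Br)cc1 | intermediate (not isolated)
5 | methyl 4-(2-bromo-4-hydroxy-6-methoxyphenoxy)benzoate | COC(=O)c1ccc(Oc2c(OC)cc(O)cc2Br)cc1 | intermediate
6 | methyl 4-[4-(benzyloxy)-2-bromo-6-methoxyphenoxy]benzoate | COC(=O)c1ccc(Oc2c(OC)cc(OCc3ccccc3)cc2Br)cc1 | intermediate
7 | methyl 4-[4-(benzyloxy)-2-methoxy-6-(4,4,5,5-tetramethyl-1,3,2-dioxaborolan-2-yl)phenoxy]benzoate | COC(=O)c1ccc(Oc2c(OC)cc(OCc3ccccc3)cc2B3OC(C)(C)C(C)(C)O3)cc1 | intermediate (not isolated)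
8 | methyl 4-[4-(benzyloxy)-2-hydroxy-6-methoxyphenoxy]benzoate | COC(=O)c1ccc(Oc2c(OC)cc(OCc3ccccc3)cc2O)cc1 | intermediate
9 | methyl 4-[4-(benzyloxy)-3-formyl-2-hydroxy-6-methoxyphenoxy]benzoate | COC(=O)c1ccc(Oc2c(OC)cc(OCc3ccccc3)c(C=O)c2O)cc1 | intermediate
10 | 4-methoxybenzoyl chloride | COc1ccc(C(=O)Cl)cc1 | starting material
11 | trimethylsulfoxonium iodide | C[S+](C)(C)=O.[I-] | starting material
12 | dimethylsulfoxonium methylide | C=S(C)(C)=O | intermediate (not isolated)
13 | dimethylsulfoxonium 2-(4-methoxyphenyl)-2-oxoethylide | COc1ccc(C(=O)C=S(C)(C)=O)cc1 | intermediate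
14 | methyl 4-[4-(benzyloxy)-2-hydroxy-6-methoxy-3-[3-(4-methoxyphenyl)-3-oxopropanoyl]phenoxy]benzoate | COC(=O)c1ccc(Oc2c(OC)cc(OCc3ccccc3)c(C(=O)CC(=O)c3ccc(OC)cc3)c2O)cc1 | intermediate (not isolated)
15 | methyl 4-[[5-(benzyloxy)-7-methoxy-2-(4-methoxyphenyl)-4-oxo-4H-chromen-8-yl]oxy]benzoate | COC(=O)c1ccc(Oc2c(OC)cc(OCc3ccccc3)c3c(=O)cc(-c4ccc(OC)cc4)oc23)cc1 | intermediate
16 | 1-(2,4,6-trihydroxyphenyl)ethanone | CC(=O)c1c(O)cc(O)cc1O | starting material
17 | 1-[2,4-bis(benzyloxy)-6-hydroxyphenyl]ethanone | CC(=O)c1c(O)cc(OCc2ccccc2)cc1OCc1ccccc1 | intermediate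
18 | 1-[2,4-bis(benzyloxy)-6-hydroxyphenyl]-3-[4-[[5-(benzyloxy)-7-methoxy-2-(4-methoxyphenyl)-4-oxo-4H-chromen-8-yl]oxy]phenyl]propane-1,3-dione | COc1ccc(-c2cc(=O)c3c(OCc4ccccc4)cc(OC)c(Oc4ccc(C(=O)CC(=O)c5c(O)cc(OCc6ccccc6)cc5OCc5ccccc5)cc4)c3o2)cc1 | intermediate
19 | 5-(benzyloxy)-8-[4-[5,7-bis(benzyloxy)-4-oxo-4H-chromen-2-yl]phenoxy]-7-methoxy-2-(4-methoxyphenyl)-4H-chromen-4-one | COc1ccc(-c2cc(=O)c3c(OCc4ccccc4)cc(OC)c(Oc4ccc(-c5cc(=O)c6c(OCc7ccccc7)cc(OCc7ccccc7)cc6o5)cc4)c3o2)cc1 | intermediate
20 | 8-[4-(5,7-dihydroxy-4-oxo-4H-chromen-2-yl)phenoxy]-5-hydroxy-7-methoxy-2-(4-methoxyphenyl)-4H-chromen-4-one | COc1ccc(-c2cc(=O)c3c(O)cc(OC)c(Oc4ccc(-c5cc(=O)c6c(O)cc(O)cc6o5)cc4)c3o2)cc1 | target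

## Step count and least certain steps

Total step count: 11. Longest linear sequence: 9 steps (steps 1, 2, 3, 4, 5, 7, 9, 10, 11, from 1 to 20); steps 6 and 8 make the side fragments 13 and 17.

**Step 7 (key step).** The most likely failure is slow or incomplete activation of the formyl C–H bond. The formyl group is flanked by hydroxyl and benzyloxy, and the aryloxy oxygen beside the phenol can compete for the metal. Meanwhile the ylide is used up by protonation or carbene dimerisation, and dehydration of 14 may stall. The fallback sets out from 9 and comes back at 15. Addition of (4-methoxyphenyl)ethynyllithium (from 1-ethynyl-4-methoxybenzene and n-BuLi, 2.2 equiv, THF, −78 °C, where the aldehyde reacts well before the benzoate) should give racemic methyl 4-[4-(benzyloxy)-2-hydroxy-3-[1-hydroxy-3-(4-methoxyphenyl)prop-2-yn-1-yl]-6-methoxyphenoxy]benzoate F1. MnO2 in CH2Cl2 should oxidise it to the ynone methyl 4-[4-(benzyloxy)-2-hydroxy-6-methoxy-3-[3-(4-methoxyphenyl)prop-2-ynoyl]phenoxy]benzoate F2. Et2NH in EtOH should then close the pyranone by 6-endo oxa-Michael addition through the enaminone, giving 15.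

**Step 1.** The most likely failure is slow substitution, because the phenoxide is 2,6-disubstituted and the fluoride is activated only by an ester. Long heating then invites demethylation of the ester by phenoxide or fluoride. The fallback sets out from 1 and comes back at 3. The salt (4-methoxycarbonylphenyl)(2,4,6-trimethoxyphenyl)iodonium 4-methylbenzenesulfonate F3 is made in one pot from methyl 4-iodobenzoate (mCPBA, TsOH·H2O, MeCN, then 1,3,5-trimethoxybenzene). It should transfer its electron-poor aryl group to the potassium phenoxide of 1 (K2CO3, MeCN, 40 °C) by ligand coupling at iodine, with no need for an activated fluoride.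

**Step 2.** The most likely failure is erosion of site selectivity as conversion is pushed: borylation ortho to the methoxy group or on the benzoate ring, or double borylation. The fallback sets out from 2 and comes back at 5, using an aldehyde as the masked phenol. Substitution of 2 by commercial 3-bromo-4-hydroxy-5-methoxybenzaldehyde (Cs2CO3, DMSO, 130 °C; slower, because this phenoxide is deactivated, or by aryl transfer as in the fallback for step 1) should give methyl 4-(2-bromo-4-formyl-6-methoxyphenoxy)benzoate F4. Baeyer–Villiger oxidation with mCPBA (CH2Cl2, 40 °C) should give the formate methyl 4-[2-bromo-4-(formyloxy)-6-methoxyphenoxy]benzoate F5, and K2CO3 (cat.) in MeOH should release 5.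

**Step 9.** The most likely failure is attack of the enolate or the amide base on C2 of the chromone in 15 (conjugate addition, ring opening) in competition with acylation, or incomplete conversion through proton exchange. The fallback sets out from 15 and comes back at 18, by Baker–Venkataraman rearrangement. LiOH in THF/H2O at rt should give 4-[[5-(benzyloxy)-7-methoxy-2-(4-methoxyphenyl)-4-oxo-4H-chromen-8-yl]oxy]benzoic acid F6. Esterification with the phenol of 17 (N-(3-dimethylaminopropyl)-N'-ethylcarbodiimide hydrochloride, DMAP, CH2Cl2) should give 2-acetyl-3,5-bis(benzyloxy)phenyl 4-[[5-(benzyloxy)-7-methoxy-2-(4-methoxyphenyl)-4-oxo-4H-chromen-8-yl]oxy]benzoate F7. KOH in pyridine at 50 °C should then move the aroyl group from oxygen to the enolate carbon intramolecularly, giving 18 without excess external nucleophile.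

**Step 11.** The most likely failure is partial reduction of a chromone C2=C3 bond, or stalling because partly debenzylated material precipitates on the catalyst. The fallback sets out from 19 and comes back at 20. BCl3 with pentamethylbenzene as benzyl-cation scavenger (CH2Cl2, −78 °C) should cleave the three benzyl ethers heterolytically. At this temperature the 7-methoxy and 4'-methoxy groups, which are not peri to a carbonyl, should remain, and no reducible bond is exposed.

## Further compounds

F1 | step 7 | methyl 4-[4-(benzyloxy)-2-hydroxy-3-[1-hydroxy-3-(4-methoxyphenyl)prop-2-yn-1-yl]-6-methoxyphenoxy]benzoate (racemic) | COC(=O)c1ccc(Oc2c(OC)cc(OCc3ccccc3)c(C(O)C#Cc3ccc(OC)cc3)c2O)cc1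
F2 | step 7 | methyl 4-[4-(benzyloxy)-2-hydroxy-6-methoxy-3-[3-(4-methoxyphenyl)prop-2-ynoyl]phenoxy]benzoate | COC(=O)c1ccc(Oc2c(OC)cc(OCc3ccccc3)c(C(=O)C#Cc3ccc(OC)cc3)c2O)cc1
F3 | step 1 | (4-methoxycarbonylphenyl)(2,4,6-trimethoxyphenyl)iodonium 4-methylbenzenesulfonate | COC(=O)c1ccc([I+]c2c(OC)cc(OC)cc2OC)cc1.Cc1ccc(S(=O)(=O)[O-])cc1
F4 | step 2 | methyl 4-(2-bromo-4-formyl-6-methoxyphenoxy)benzoate | COC(=O)c1ccc(Oc2c(OC)cc(C=O)cc2Br)cc1
F5 | step 2 | methyl 4-[2-bromo-4-(formyloxy)-6-methoxyphenoxy]benzoate | COC(=O)c1ccc(Oc2c(OC)cc(OC=O)cc2Br)cc1
F6 | step 9 | 4-[[5-(benzyloxy)-7-methoxy-2-(4-methoxyphenyl)-4-oxo-4H-chromen-8-yl]oxy]benzoic acid | COc1ccc(-c2cc(=O)c3c(OCc4ccccc4)cc(OC)c(Oc4ccc(C(=O)O)cc4)c3o2)cc1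
F7 | step 9 | 2-acetyl-3,5-bis(benzyloxy)phenyl 4-[[5-(benzyloxy)-7-methoxy-2-(4-methoxyphenyl)-4-oxo-4H-chromen-8-yl]oxy]benzoate | COc1ccc(-c2cc(=O)c3c(OCc4ccccc4)cc(OC)c(Oc4ccc(C(=O)Oc5cc(OCc6ccccc6)cc(OCc6ccccc6)c5C(C)=O)cc4)c3o2)cc1
F0 | step 11 | none | none
A1 | alternative 1 | 2-[4-(ethynyloxy)-3-methoxy-5-(methoxymethoxy)phenyl]-1,3-dioxolane | C#COc1c(OC)cc(C2OCCO2)cc1OCOC
A2 | alternative 1 | methyl coumalate (methyl 2-oxo-2H-pyran-5-carboxylate) | COC(=O)c1ccc(=O)oc1
A3 | alternative 1 | methyl 4-[4-(1,3-dioxolan-2-yl)-2-methoxy-6-(methoxymethoxy)phenoxy]benzoate | COC(=O)c1ccc(Oc2c(OC)cc(C3OCCO3)cc2OCOC)cc1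
A4 | alternative 2 | 4-hydroxy-6-[(E)-4-[4-[[5-hydroxy-7-methoxy-2-(4-methoxyphenyl)-4-oxo-4H-chromen-8-yl]oxy]phenyl]-2-oxobut-3-en-1-yl]-2H-pyran-2-one | O=C(Cc1cc(O)cc(=O)o1)/C=C/c1ccc(Oc2c(OC)cc(O)c3c(=O)cc(-c4ccc(OC)cc4)oc23)cc1
A5 | alternative 2 | (E)-3-[4-[[5-hydroxy-7-methoxy-2-(4-methoxyphenyl)-4-oxo-4H-chromen-8-yl]oxy]phenyl]-1-(2,4,6-trihydroxyphenyl)prop-2-en-1-one | O=C(/C=C/c1ccc(Oc2c(OC)cc(O)c3c(=O)cc(-c4ccc(OC)cc4)oc23)cc1)c1c(O)cc(O)cc1O
A6 | alternative 3 | (Z)-3-[2-(4-acetylphenoxy)-5-hydroxy-3-methoxyphenoxy]-3-(4-methoxyphenyl)prop-2-enoic acid | CC(=O)c1ccc(Oc2c(OC)cc(O)cc2O/C(=C\C(=O)O)c2ccc(OC)cc2)cc1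
A7 | alternative 3 | 8-(4-acetylphenoxy)-5-hydroxy-7-methoxy-2-(4-methoxyphenyl)-4H-chromen-4-one | CC(=O)c1ccc(Oc2c(OC)cc(O)c3c(=O)cc(-c4ccc(OC)cc4)oc23)cc1
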